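Count what is left. With that I opened the meeting at the board, with the flask and the earlier south-east run written up beside the questions.

| flask | starting material | coupling partner | free catalyst | remark |
|---|---|---|---|---|
| south-east | 2 M | 0.50 equiv | 2 mol% | run made earlier |
| flask | 2.0 M | 1.00 equiv | 2 mol% |  |

south-east run (percent of the starting material charged)

| time / min | product / % | starting material / % |
|---|---|---|
| 0.417 | 5.2 | 76.1 |
| 0.667 | 8.7 | 66.9 |
| 1.33 | 15.7 | 47.7 |
| 2.50 | 26.2 | 30.5 |
| 5.00 | 40.0 | 20.2 |

(standard deviation of a reading: 0.5 percentage points)

1. factor on the rate of making product when 50 % of the starting material are converted if coupling partner is charged twice over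
2. factor on the rate when 50 % of the starting material are converted if free catalyst is charged at 20 mol% instead

A colleague wanted to follow the starting material. I answered that by 5.00 min the south-east run had lost 39.8 % of its charge to something other than product, far more than the 2 mol% of catalyst can hold, so that gap points to the dormant form and says little about turnover.

I argued for counting partner instead, taking product made as partner used. The south-east run then kept a fraction 0.200 of its partner at 5.00 min. From that fraction I got 0.322 min⁻¹ and named it the fade rate, the natural logarithm of one over the fraction of partner left, divided by the time. The reading at 2.50 min gives 0.297 min⁻¹, close enough for me to treat the south-east readings as roughly pseudo-first-order in partner.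

The colleague objected that the south-east run never held more than 0.50 equiv, so carrying this to larger charges is a guess. I agreed, and committed anyway. With a steady fade rate, the rate follows partner left. The south-east reading nearest 50 % conversion shows 15.7 % product, and if I take that much as used in this flask too, doubled partner gives a factor of 2.19. If the fade rate scales with catalyst, 20 mol% against 2 mol% gives a factor of 10.0.

The forecast put 2.1 for doubled partner and 8 for 20 mol% of free catalyst, both below mine, holding that “partner attack is rate-limiting”.

The simulation gives 1.38 for doubled partner and 8.56 for 20 mol% of free catalyst.

    starting material + free catalyst → catalyst intermediate A (k = 27.0 L mol⁻¹ s⁻¹)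
    coupling partner + catalyst intermediate A → catalyst intermediate B (k = 0.170 L mol⁻¹ s⁻¹)
    catalyst intermediate B ⇌ by-product + catalyst intermediate C (K = 0.340 M, k = 1.00 s⁻¹)
    catalyst intermediate C → free catalyst + product (k = 1.10 s⁻¹)
    starting material ⇌ dormant form (K = 1.50, k = 0.00790 s⁻¹)

In this flask at 50 % conversion, catalyst intermediate A is 55.2 % of the catalyst, and the other forms hold the remainder. Run the south-east fade rate of 0.322 min⁻¹ forward to 4.00 min, and this flask should keep 27.6 % of its partner, but at that time it keeps 40 %. That makes the fade rate of this flask, averaged up to that time, 0.228 min⁻¹, which is 0.708 of the south-east value.

The earlier runs and the new flask come from a simulation on assumed constants, and the scatter is random.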